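1. Start from a one-step world: each substrate goes to its own product in one step. If the two steps share one constant, the two products stay equal and their excess is zero. That is the zero of the scale. Any other case is measured by the ratio s of left-handed to right-handed product, and the excess is e = (s − 1)/(s + 1). In a one-step world, s at the start is the selectivity factor.

the same everywhere: reagent 13.2 mM; free catalyst 0.27 mM
- north-east: left-handed substrate 11 mM; right-handed substrate 11 mM; impurity 17 µM; run made earlier
- north: left-handed substrate 11 mM; right-handed substrate 11 mM; impurity 26 µM; run made earlier
- south-east: left-handed substrate 5.5 mM; right-handed substrate 5.5 mM; impurity 34 µM; run made earlier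
- flask: left-handed substrate 11 mM; right-handed substrate 11 mM; impurity 34 µM; time 25 min

- north-east (time / min: left-handed product / %, right-handed product / %): 2.00: 7, 2; 6.00: 16, 6; 10.0: 19, 3; 15.0: 23, 6; 25.0: 30, 10; 30.0: 34, 7
- north (time / min: left-handed product / %, right-handed product / %): 5.00: 12, 5; 10.0: 19, 2; 15.0: 26, 7; 20.0: 27, 5; 25.0: 32, 5; 30.0: 33, 8
- south-east (time / min: left-handed product / %, right-handed product / %): 6.00: 19, 2; 12.0: 28, 5; 20.0: 41, 12; 25.0: 41, 7; 30.0: 39, 10

(readings scatter by 2 percentage points)

- free catalyst is single-handed; left-handed substrate and right-handed substrate are mirror images of each other, charged as a racemate, each of them at the stated concentration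
- an excess is the difference of the two amounts in percent of their sum
- an excess is below zero if the other one leads

* excess of left-handed product over right-handed product in the product at 30 s
* excess of left-handed product over right-handed product in the product at 25 min
* part of the left-handed substrate and right-handed substrate charged together that has reacted at 25 min

2. First way: sum the north-east and north readings at 25.0 min and 30.0 min. These runs share the flask's substrate but hold less impurity. You get s = 4.30, so e = 62.3%.

3. Second way: sum the whole south-east run. It shares the flask's impurity but has half the substrate. You get s = 4.67, so e = 64.7%. The two ways agree within the scatter, so I pool them: s = 4.50, the ratio of left-handed to right-handed product, and e = 63.6%.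

4. The first readings of the north-east and north runs part from this: they give s = 2.69. These are the ones that cheat. Their right-handed product readings are 2%, 6% and 5%, each good to 2 percentage points. In a one-step world the faster substrate also thins out first, so the excess falls with time, not rises. I therefore put eb at 63.6% and ea at that value or a little above.

5. The forecast, “Treating this as a kinetic resolution”, gave ea 68% (50% to 82%), eb 63% (53% to 72%) and cb 38% (32% to 42%).

6. The flask gives ea 67.5%, eb 66.7% and cb 35.7%.

    reagent + catalyst intermediate A → free catalyst + left-handed product (k = 15.0 M⁻¹ s⁻¹)
    reagent + catalyst intermediate B → free catalyst + right-handed product (k = 1.10 M⁻¹ s⁻¹)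
    free catalyst + left-handed substrate ⇌ catalyst intermediate A (K = 120 M⁻¹, k = 100 M⁻¹ s⁻¹)
    free catalyst + right-handed substrate ⇌ catalyst intermediate B (K = 250 M⁻¹, k = 2500 M⁻¹ s⁻¹)
    reagent + free catalyst → spent catalyst B (k = 0.240 M⁻¹ s⁻¹)
    left-handed substrate ⇌ right-handed substrate (k = 0.00140 s⁻¹)
    free catalyst + impurity → spent catalyst A (k = 1600 M⁻¹ s⁻¹)

At 25.0 min the flask holds 29.4% left-handed and 5.88% right-handed product, so its s = 5.00; the 4.50 pooled from the earlier runs remains a reading with their scatter. Catalyst intermediate B returns to free catalyst and right-handed substrate, and that return is the main reason for the excess: the same flask without it ends with an excess of −98.5% in place of 66.7%. The neighbour flask with 53 mM of reagent ends with s = 2.99 and an excess of 49.9%.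

All runs stem from a simulated flask from invented constants; scatter was added.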